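**Strategy.** The ten-membered carbocycle is closed last among the skeletal bonds, at C1–C2 (germacrane numbering): the bond between oxirane carbon C1 and C2 of the 2Z,4Z-diene. The feature exploited is that C1 sits between the oxygenated quaternary C10 and an sp2 carbon: C1 is carried as an aldehyde beside the C10 silyloxy centre and C2 as an iodoalkyne on a 4Z-enyne that folds the seco-chain. One nickel/chromium-mediated alkynylation closes the ring and sets the C1 carbinol anti to O10 (Felkin–Anh). Semi-hydrogenation then gives the Z,Z-diene, and displacement of the C1 sulfonate by O10 with inversion forms the trans-oxirane.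

Key step: step 15

Remark: germacrane numbering is used throughout (C1–C10 ring, C11–C13 lactone unit); the zinc Barbier union of step 9 is assumed to follow the closed chair model (8S carbinol), and the inverting esterification of step 12 is chosen on that basis.

**Route**

Step 1
Reactants: 1 (Z)-3-methylpent-2-en-4-yn-1-ol
Product: 3 (Z)-3-methyl-5-(trimethylsilyl)pent-2-en-4-yn-1-ol, via bis(trimethylsilyl) derivative 2 (not isolated)
Conditions: n-BuLi (2.2 equiv), THF, −78 °C; Me3SiCl (2.4 equiv), −78 °C → rt; then 1 M HCl, rt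
Reagents that add atoms: chlorotrimethylsilane, C[Si](C)(C)Cl
Why: The alkoxide/acetylide dianion is silylated on O and C and the labile O–Si bond is then hydrolysed selectively by dilute acid (standard acetylide C-silylation), the 4Z-alkene being untouched.

Step 2
Reactants: 3 (Z)-3-methyl-5-(trimethylsilyl)pent-2-en-4-yn-1-ol
Product: 4 (Z)-3-methyl-5-(trimethylsilyl)pent-2-en-4-ynal
Conditions: MnO2 (15 equiv), CH2Cl2, rt
Reagents that add atoms: none
Why: Allylic oxidation with MnO2 is neutral and should give the enal without Z→E isomerisation.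

Step 3
Reactants: 4 (Z)-3-methyl-5-(trimethylsilyl)pent-2-en-4-ynal
Product: 5 (3S,4Z)-5-methyl-7-(trimethylsilyl)hepta-1,4-dien-6-yn-3-ol
Conditions: divinylzinc (1.5 equiv), (2S)-(−)-3-exo-morpholinoisoborneol (10 mol %), toluene/hexane, −20 → 0 °C; aq NH4Cl
Reagents that add atoms: divinylzinc, C=C[Zn]C=C
Why: Amino-alcohol-catalysed asymmetric organozinc 1,2-addition (Oppolzer-type vinylation), in which the (−)-ligand should deliver the vinyl group to the Si face of the aldehyde and so set C6 as the 3S carbinol.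

Step 4
Reactants: 5 (3S,4Z)-5-methyl-7-(trimethylsilyl)hepta-1,4-dien-6-yn-3-ol; 6 2-(bromomethyl)acrylic acid
Product: 7 (3S,4Z)-5-methyl-7-(trimethylsilyl)hepta-1,4-dien-6-yn-3-yl 2-(bromomethyl)prop-2-enoate
Conditions: DCC, DMAP (5 mol %), CH2Cl2, −10 → 0 °C
Reagents that add atoms: none
Why: Steglich esterification at low temperature with only catalytic DMAP should acylate the carbinol without N-alkylation by the allylic bromide and without touching the stereocentre.

Step 5
Reactants: 7 (3S,4Z)-5-methyl-7-(trimethylsilyl)hepta-1,4-dien-6-yn-3-yl 2-(bromomethyl)prop-2-enoate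
Product: 8 (5R)-3-(bromomethyl)-5-[(1Z)-2-methyl-4-(trimethylsilyl)but-1-en-3-yn-1-yl]furan-2(5H)-one
Conditions: second-generation Grubbs catalyst RuCl2(=CHPh)(PCy3)(H2IMes) (5–10 mol %), CH2Cl2 (5 mM), 40 °C
Reagents that add atoms: none
Why: Ring-closing metathesis: the ruthenium alkylidene forms at the monosubstituted vinyl group and closes onto the acrylate to give the butenolide, the silyl-capped, trisubstituted enyne being a poor metathesis partner.

Step 6
Reactants: 9 (S)-2-methylglycidol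
Product: 10 (2R)-2-methylpent-4-ene-1,2-diol
Conditions: vinylmagnesium bromide (3 equiv), CuI (10 mol %), THF, −40 → 0 °C; aq NH4Cl
Reagents that add atoms: vinylmagnesium bromide, C=C[Mg]Br
Why: Copper-catalysed Grignard opening of the epoxide at its unsubstituted CH2 leaves the quaternary centre (future C10) untouched, and the Payne rearrangement of this alkoxide is degenerate.

Step 7
Reactants: 10 (2R)-2-methylpent-4-ene-1,2-diol
Product: 11 (2R)-2-methyl-1,2-bis(triethylsilyloxy)pent-4-ene
Conditions: Et3SiOTf (2.5 equiv), 2,6-lutidine, CH2Cl2, −78 → 0 °C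
Reagents that add atoms: triethylsilyl trifluoromethanesulfonate, CC[Si](CC)(CC)OS(=O)(=O)C(F)(F)F
Why: The silyl triflate is reactive enough to silylate the tertiary as well as the primary hydroxyl.

Step 8
Reactants: 11 (2R)-2-methyl-1,2-bis(triethylsilyloxy)pent-4-ene
Product: 13 (3R)-3-methyl-3,4-bis(triethylsilyloxy)butanal, via secondary ozonide 12 (not isolated)
Conditions: O3, CH2Cl2, −78 °C; then PPh3, −78 °C → rt
Reagents that add atoms: ozone, [O-][O+]=O
Why: Ozonolysis with reductive work-up cleaves the terminal alkene to the C8 aldehyde, the silyl ethers being inert.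

Step 9
Reactants: 8 (5R)-3-(bromomethyl)-5-[(1Z)-2-methyl-4-(trimethylsilyl)but-1-en-3-yn-1-yl]furan-2(5H)-one; 13 (3R)-3-methyl-3,4-bis(triethylsilyloxy)butanal
Product: 14 (4R,5R)-4-[(1S,3R)-1-hydroxy-3-methyl-3,4-bis(triethylsilyloxy)butyl]-3-methylidene-5-[(1Z)-2-methyl-4-(trimethylsilyl)but-1-en-3-yn-1-yl]oxolan-2-one
Conditions: Zn dust, THF/sat. aq NH4Cl (5:1), 0 °C → rt
Reagents that add atoms: none
Why: Barbier-type 2-(alkoxycarbonyl)allylation in which the allylzinc reacts at C7 (SE2′) through a closed chair transition state, the aldehyde approaching anti to the C6 alkenyl group (6,7-trans lactone) and, because the ring locks the allyl unit in the E-crotyl-type geometry, giving the 7,8-anti carbinol (8S), the C8 epimer that step 12 inverts.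

Step 10
Reactants: 15 (E)-2-methylbut-2-en-1-ol (tiglyl alcohol)
Product: 16 (2R,3R)-2,3-epoxy-2-methylbutan-1-ol
Conditions: Ti(OiPr)4 (10 mol %), D-(−)-diethyl tartrate (12 mol %), t-BuOOH, 4 Å molecular sieves, CH2Cl2, −20 °C
Reagents that add atoms: tert-butyl hydroperoxide, CC(C)(C)OO
Why: Sharpless asymmetric epoxidation, in which the D-(−)-tartrate complex delivers oxygen to the alkene face that gives the 2R,3R epoxy alcohol.

Step 11
Reactants: 16 (2R,3R)-2,3-epoxy-2-methylbutan-1-ol
Product: 17 (2S,3R)-2,3-epoxy-2-methylbutanoic acid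
Conditions: TEMPO (20 mol %), PhI(OAc)2 (2.2 equiv), MeCN/H2O (1:1), 0 °C → rt
Reagents that add atoms: water, O
Why: Oxoammonium oxidation via the aldehyde hydrate gives the acid under conditions that leave the oxirane intact, and only the CIP descriptor at C2 changes.

Step 12
Reactants: 14 (4R,5R)-4-[(1S,3R)-1-hydroxy-3-methyl-3,4-bis(triethylsilyloxy)butyl]-3-methylidene-5-[(1Z)-2-methyl-4-(trimethylsilyl)but-1-en-3-yn-1-yl]oxolan-2-one; 17 (2S,3R)-2,3-epoxy-2-methylbutanoic acid
Product: 18 (1R,3R)-3-methyl-1-{(2R,3R)-4-methylidene-2-[(1Z)-2-methyl-4-(trimethylsilyl)but-1-en-3-yn-1-yl]-5-oxooxolan-3-yl}-3,4-bis(triethylsilyloxy)butyl (2S,3R)-2,3-dimethyloxirane-2-carboxylate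
Conditions: PPh3, DIAD, toluene, 0 °C → rt
Reagents that add atoms: none
Why: Mitsunobu esterification, in which the C8 oxyphosphonium ion is displaced by the carboxylate of the fairly acidic glycidic acid 17 with inversion, installing the side chain and correcting C8 to 8R in one operation.

Step 13
Reactants: 18 (the C8 ester with the trimethylsilyl alkyne)
Product: 19 (1R,3R)-1-{(2R,3R)-2-[(1Z)-4-iodo-2-methylbut-1-en-3-yn-1-yl]-4-methylidene-5-oxooxolan-3-yl}-3-methyl-3,4-bis(triethylsilyloxy)butyl (2S,3R)-2,3-dimethyloxirane-2-carboxylate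
Conditions: N-iodosuccinimide (1.2 equiv), AgNO3 (10 mol %), acetone, rt, dark
Reagents that add atoms: N-iodosuccinimide, O=C1CCC(=O)N1I
Why: Silver-catalysed iododesilylation converts the alkynylsilane directly into the 1-iodoalkyne under neutral conditions that spare the silyl ethers, the oxirane ester and the methylene lactone.

Step 14
Reactants: 19 (the iodoalkyne bis-silyl ether)
Product: 20 (1R,3R)-1-{(2R,3R)-2-[(1Z)-4-iodo-2-methylbut-1-en-3-yn-1-yl]-4-methylidene-5-oxooxolan-3-yl}-3-methyl-4-oxo-3-(triethylsilyloxy)butyl (2S,3R)-2,3-dimethyloxirane-2-carboxylate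
Conditions: (COCl)2 (4 equiv), DMSO (8 equiv), CH2Cl2, −78 → −40 °C; then Et3N, −78 → 0 °C
Reagents that add atoms: none
Why: Swern conditions cleave a primary triethylsilyl ether and oxidise it in the same flask to the aldehyde, while the hindered tertiary silyl ether on O10 survives and the α-quaternary aldehyde cannot epimerise.

Step 15
Reactants: 20 (the iodoalkyne aldehyde)
Product: 21 (1S,6R,7R,8R,10R)-1-hydroxy-10-(triethylsilyloxy)-8-[(2S,3R)-2,3-epoxy-2-methylbutanoyloxy]germacra-4Z,11(13)-dien-2-yn-6,12-olide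
Conditions: CrCl2 (10 equiv), NiCl2 (2 mol %), THF/DMF (3:1), 3 mM, slow addition of 20, rt
Reagents that add atoms: none
Why: CrCl2 reduces NiCl2 to zerovalent nickel, which inserts into the C(sp)–I bond, and transmetalation gives an alkynyl trivalent-chromium species that adds only to the aldehyde, so the lactone, its methylene acceptor, the oxirane ester and the silyl ether are left alone. The closest known reaction type is the Nozaki–Hiyama–Kishi (Takai) alkynylation used to macrocyclise iodoalkyne aldehydes, and base-mediated acetylide closures of ten-membered Z-enyne rings are direct analogues. The ten-membered carbocycle closes in a 10-exo-trig mode by attack of C2 on the C1 carbonyl. The new stereocentre C1 is controlled by C10: in the polar Felkin–Anh arrangement the C10–OSiEt3 bond lies anti to the incoming alkynyl group and the nucleophile passes the methyl group and not the C9 methylene, which should give the 1S (1,2-anti) carbinol. The step needs ring closure to beat oligomerisation, which high dilution and the U-turn imposed by the 4Z-alkene (C6 and the alkyne cis) should secure, and it needs non-chelated addition, which the bulky silyl ether on O10 should secure.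

Step 16
Reactants: 21 (the macrocyclic propargylic alcohol)
Product: 22 (1S,6R,7R,8R,10R)-1,10-dihydroxy-8-[(2S,3R)-2,3-epoxy-2-methylbutanoyloxy]germacra-4Z,11(13)-dien-2-yn-6,12-olide
Conditions: HF·pyridine, pyridine, THF, 0 °C → rt
Reagents that add atoms: none
Why: Buffered fluoride removes the tertiary triethylsilyl ether while the ring is still at the acid-tolerant propargylic stage.

Step 17
Reactants: 22 (the macrocyclic enyne diol)
Product: 23 (1S,6R,7R,8R,10R)-1,10-dihydroxy-8-[(2S,3R)-2,3-epoxy-2-methylbutanoyloxy]germacra-2Z,4Z,11(13)-trien-6,12-olide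
Conditions: H2 (1 atm), Pd/CaCO3 poisoned with Pb(OAc)2 (Lindlar catalyst), quinoline, EtOAc, rt, monitored closely
Reagents that add atoms: none
Why: Lindlar syn-semi-hydrogenation of the strained conjugated ring alkyne should be much faster than reduction of any alkene and sets the 2Z geometry, completing the Z,Z-diene.

Step 18
Reactants: 23 (the Z,Z-diene 1,10-diol)
Product: 25 (1R,6R,7R,8R,10R)-1,10-epoxy-8-[(2S,3R)-2,3-epoxy-2-methylbutanoyloxy]germacra-2Z,4Z,11(13)-trien-6,12-olide (CNP0122107.1), via C1 mesylate 24 (not isolated)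
Conditions: Ms2O (1.2 equiv), Et3N, CH2Cl2, −40 °C; then DBU, −40 → 0 °C
Reagents that add atoms: none
Why: Only the secondary C1 hydroxyl is sulfonylated (the tertiary C10 hydroxyl is inert) and DBU then triggers an intramolecular Williamson (3-exo-tet) displacement by O10 with inversion at C1, turning the anti-diol into the trans-oxirane (1R,10R).

**Compound list**

1 | (Z)-3-methylpent-2-en-4-yn-1-ol | C#C/C(C)=C\CO | starting material
2 | (Z)-trimethyl{[3-methyl-5-(trimethylsilyl)pent-2-en-4-yn-1-yl]oxy}silane | C[Si](C)(C)OC/C=C(C)\C#C[Si](C)(C)C | intermediate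
3 | (Z)-3-methyl-5-(trimethylsilyl)pent-2-en-4-yn-1-ol | OC/C=C(C)\C#C[Si](C)(C)C | intermediate
4 | (Z)-3-methyl-5-(trimethylsilyl)pent-2-en-4-ynal | O=C/C=C(C)\C#C[Si](C)(C)C | intermediate
5 | (3S,4Z)-5-methyl-7-(trimethylsilyl)hepta-1,4-dien-6-yn-3-ol | C=C[C@H](O)/C=C(C)\C#C[Si](C)(C)C | intermediate
6 | 2-(bromomethyl)acrylic acid | C=C(CBr)C(=O)O | starting material
7 | (3S,4Z)-5-methyl-7-(trimethylsilyl)hepta-1,4-dien-6-yn-3-yl 2-(bromomethyl)prop-2-enoate | C=C(CBr)C(=O)O[C@@H](C=C)/C=C(C)\C#C[Si](C)(C)C | intermediate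
8 | (5R)-3-(bromomethyl)-5-[(1Z)-2-methyl-4-(trimethylsilyl)but-1-en-3-yn-1-yl]furan-2(5H)-one | BrCC1=C[C@@H](/C=C(C)\C#C[Si](C)(C)C)OC1=O | intermediate
9 | (S)-2-methylglycidol, (S)-(2-methyloxiran-2-yl)methanol | OC[C@@]1(C)CO1 | starting material
10 | (2R)-2-methylpent-4-ene-1,2-diol | OC[C@](C)(O)CC=C | intermediate
11 | (2R)-2-methyl-1,2-bis(triethylsilyloxy)pent-4-ene | CC[Si](CC)(CC)OC[C@](C)(O[Si](CC)(CC)CC)CC=C | intermediate
12 | secondary ozonide (1,2,4-trioxolane) of 11, mixture at the ozonide carbon | CC[Si](CC)(CC)OC[C@](C)(O[Si](CC)(CC)CC)CC1OCOO1 | intermediate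
13 | (3R)-3-methyl-3,4-bis(triethylsilyloxy)butanal | CC[Si](CC)(CC)OC[C@](C)(O[Si](CC)(CC)CC)CC=O | intermediate
14 | (4R,5R)-4-[(1S,3R)-1-hydroxy-3-methyl-3,4-bis(triethylsilyloxy)butyl]-3-methylidene-5-[(1Z)-2-methyl-4-(trimethylsilyl)but-1-en-3-yn-1-yl]oxolan-2-one (C6 R, C7 R, C8 S, C10 R) | C=C1C(=O)O[C@H](/C=C(C)\C#C[Si](C)(C)C)[C@H]1[C@@H](O)C[C@@](C)(O[Si](CC)(CC)CC)CO[Si](CC)(CC)CC | intermediate
15 | (E)-2-methylbut-2-en-1-ol (tiglyl alcohol) | C/C=C(\C)CO | starting material
16 | (2R,3R)-2,3-epoxy-2-methylbutan-1-ol | OC[C@@]1(C)O[C@@H]1C | intermediate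
17 | (2S,3R)-2,3-epoxy-2-methylbutanoic acid | OC(=O)[C@@]1(C)O[C@@H]1C | intermediate
18 | (1R,3R)-3-methyl-1-{(2R,3R)-4-methylidene-2-[(1Z)-2-methyl-4-(trimethylsilyl)but-1-en-3-yn-1-yl]-5-oxooxolan-3-yl}-3,4-bis(triethylsilyloxy)butyl (2S,3R)-2,3-dimethyloxirane-2-carboxylate (C8 R) | C=C1C(=O)O[C@H](/C=C(C)\C#C[Si](C)(C)C)[C@H]1[C@H](OC(=O)[C@@]2(C)O[C@@H]2C)C[C@@](C)(O[Si](CC)(CC)CC)CO[Si](CC)(CC)CC | intermediate
19 | iodoalkyne analogue of 18: (1R,3R)-1-{(2R,3R)-2-[(1Z)-4-iodo-2-methylbut-1-en-3-yn-1-yl]-4-methylidene-5-oxooxolan-3-yl}-3-methyl-3,4-bis(triethylsilyloxy)butyl (2S,3R)-2,3-dimethyloxirane-2-carboxylate | C=C1C(=O)O[C@H](/C=C(C)\C#CI)[C@H]1[C@H](OC(=O)[C@@]2(C)O[C@@H]2C)C[C@@](C)(O[Si](CC)(CC)CC)CO[Si](CC)(CC)CC | intermediate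
20 | C1 aldehyde: (1R,3R)-1-{(2R,3R)-2-[(1Z)-4-iodo-2-methylbut-1-en-3-yn-1-yl]-4-methylidene-5-oxooxolan-3-yl}-3-methyl-4-oxo-3-(triethylsilyloxy)butyl (2S,3R)-2,3-dimethyloxirane-2-carboxylate | C=C1C(=O)O[C@H](/C=C(C)\C#CI)[C@H]1[C@H](OC(=O)[C@@]2(C)O[C@@H]2C)C[C@@](C)(O[Si](CC)(CC)CC)C=O | intermediate
21 | (1S,6R,7R,8R,10R)-1-hydroxy-10-(triethylsilyloxy)-8-[(2S,3R)-2,3-epoxy-2-methylbutanoyloxy]germacra-4Z,11(13)-dien-2-yn-6,12-olide | C=C1C(=O)O[C@@H]2/C=C(C)\C#C[C@H](O)[C@](C)(O[Si](CC)(CC)CC)C[C@@H](OC(=O)[C@@]3(C)O[C@@H]3C)[C@@H]12 | intermediate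
22 | (1S,6R,7R,8R,10R)-1,10-dihydroxy-8-[(2S,3R)-2,3-epoxy-2-methylbutanoyloxy]germacra-4Z,11(13)-dien-2-yn-6,12-olide | C=C1C(=O)O[C@@H]2/C=C(C)\C#C[C@H](O)[C@](C)(O)C[C@@H](OC(=O)[C@@]3(C)O[C@@H]3C)[C@@H]12 | intermediate
23 | (1S,6R,7R,8R,10R)-1,10-dihydroxy-8-[(2S,3R)-2,3-epoxy-2-methylbutanoyloxy]germacra-2Z,4Z,11(13)-trien-6,12-olide | C=C1C(=O)O[C@@H]2/C=C(C)\C=C/[C@H](O)[C@](C)(O)C[C@@H](OC(=O)[C@@]3(C)O[C@@H]3C)[C@@H]12 | intermediate
24 | 1-O-methanesulfonate of 23 | C=C1C(=O)O[C@@H]2/C=C(C)\C=C/[C@H](OS(C)(=O)=O)[C@](C)(O)C[C@@H](OC(=O)[C@@]3(C)O[C@@H]3C)[C@@H]12 | intermediate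
25 | (1R,6R,7R,8R,10R)-1,10-epoxy-8-[(2S,3R)-2,3-epoxy-2-methylbutanoyloxy]germacra-2Z,4Z,11(13)-trien-6,12-olide (CNP0122107.1) | C=C1C(=O)O[C@@H]2/C=C(C)\C=C/[C@H]3O[C@]3(C)C[C@@H](OC(=O)[C@@]3(C)O[C@@H]3C)[C@@H]12 | target

**Step count.** 18 steps in total. The longest linear sequence is 13 steps (steps 1–5, 9, 12–18).

**Steps most likely to fail**

1. Step 15. Bimolecular coupling (oligomerisation) may outrun closure of the ten-membered ring, and facial selectivity at C1 may erode if trivalent chromium chelates O10 and the aldehyde oxygen. Fallback: setting out from 21 as obtained (mixture of C1 epimers), the carbinol is oxidised with Dess–Martin periodinane to the macrocyclic ynone F1. F1 is then reduced under reagent control with (R)-2-methyl-CBS-oxazaborolidine and catecholborane (alkyne as the small group), which should return the 1S alcohol and come back to the route at 21.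

2. Step 12. E2 elimination of the C8 oxyphosphonium ion towards C7, or slow SN2 at the hindered carbinol with leakage to retention through an acyloxyphosphonium pathway. Fallback: the C8 configuration is set in the C–C bond formation instead. Setting out from 8 and 13, bromide 8 is converted with hexabutylditin and Pd(PPh3)4 into the allylstannane F2. F2 is added to aldehyde 13 with BF3·OEt2 at −78 °C through an open antiperiplanar transition state (syn-selective, attack again anti to the C6 substituent), which should give the 8R carbinol F3 directly. Yamaguchi esterification of F3 with acid 17 (2,4,6-trichlorobenzoyl chloride, Et3N, DMAP), which proceeds with retention, comes back to the route at 18.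

3. Step 17. Over-reduction or palladium hydride-mediated isomerisation of the C11=C13 exocyclic methylene during semi-hydrogenation. Fallback: setting out from 22, the methylene lactone is masked as the dimethylamine Michael adduct F4 (Me2NH, THF). The ring alkyne of F4 is semi-hydrogenated over the Lindlar catalyst to the Z,Z-diene amine F5. The methylene is then regenerated by quaternisation with MeI to the ammonium iodide F6 and NaHCO3-induced elimination, which comes back to the route at 23.

Further compounds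
F1 | step 15 | (6R,7R,8R,10R)-1-oxo-10-(triethylsilyloxy)-8-[(2S,3R)-2,3-epoxy-2-methylbutanoyloxy]germacra-4Z,11(13)-dien-2-yn-6,12-olide (macrocyclic ynone) | C=C1C(=O)O[C@@H]2/C=C(C)\C#CC(=O)[C@](C)(O[Si](CC)(CC)CC)C[C@@H](OC(=O)[C@@]3(C)O[C@@H]3C)[C@@H]12
F2 | step 12 | (5R)-5-[(1Z)-2-methyl-4-(trimethylsilyl)but-1-en-3-yn-1-yl]-3-[(tributylstannyl)methyl]furan-2(5H)-one | CCCC[Sn](CCCC)(CCCC)CC1=C[C@@H](/C=C(C)\C#C[Si](C)(C)C)OC1=O
F3 | step 12 | (4R,5R)-4-[(1R,3R)-1-hydroxy-3-methyl-3,4-bis(triethylsilyloxy)butyl]-3-methylidene-5-[(1Z)-2-methyl-4-(trimethylsilyl)but-1-en-3-yn-1-yl]oxolan-2-one (C8 epimer of 14) | C=C1C(=O)O[C@H](/C=C(C)\C#C[Si](C)(C)C)[C@H]1[C@H](O)C[C@@](C)(O[Si](CC)(CC)CC)CO[Si](CC)(CC)CC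
F4 | step 17 | 13-(dimethylamino)-11,13-dihydro adduct of 22 (C11 not specified) | CN(C)CC1C(=O)O[C@@H]2/C=C(C)\C#C[C@H](O)[C@](C)(O)C[C@@H](OC(=O)[C@@]3(C)O[C@@H]3C)[C@@H]12
F5 | step 17 | 13-(dimethylamino)-11,13-dihydro adduct of 23 (C11 not specified) | CN(C)CC1C(=O)O[C@@H]2/C=C(C)\C=C/[C@H](O)[C@](C)(O)C[C@@H](OC(=O)[C@@]3(C)O[C@@H]3C)[C@@H]12
F6 | step 17 | N-methyl ammonium iodide of F5 | C[N+](C)(C)CC1C(=O)O[C@@H]2/C=C(C)\C=C/[C@H](O)[C@](C)(O)C[C@@H](OC(=O)[C@@]3(C)O[C@@H]3C)[C@@H]12.[I-]
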